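The cyclohexane ring C1–C2–C3–C4–C4a–C8a is closed last, at C1–C8a. Two features are exploited: C1 is a benzylic carbon bearing a 4-oxygenated aryl group and ionises readily to a quinone-methide-type cation, and C8a is para to the C6 oxygen of the fused arene. The trans C2/C3 bis(hydroxymethyl) unit is carried as a 5-menthyloxy butyrolactone. In one flask a lithiated aryl dithiane (C4 with the fused arene), (5R)-5-menthyloxyfuranone (C2, C3, both CH2OH carbons) and O-benzylvanillin (C1 with the pendant aryl) are joined by conjugate addition and aldol reaction; acid then closes the ring by Friedel–Crafts alkylation. C3, C2 and C1 are set in sequence from the single acetal stereocentre.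

Key step: step 2

Assumption: tetralin numbering (C1 = ArCH, C4 = benzylic CH2, oxygens on C6 and C7) is used for all bicyclic compounds, and (5R)-5-(l-menthyloxy)furan-2(5H)-one is taken as a purchasable compound.

Step 1
Reactants: 1 3-(benzyloxy)-4-methoxybenzaldehyde
Product: 2 2-[3-(benzyloxy)-4-methoxyphenyl]-1,3-dithiane
Conditions: HS(CH2)3SH, BF3·OEt2 (cat.), CH2Cl2, 0 °C → rt
Reagents that add atoms: propane-1,3-dithiol, SCCCS
Why: Lewis-acid-catalysed dithioacetalisation of an aryl aldehyde installs the Corey–Seebach umpolung handle for the future C4 and creates no stereocentre.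

Step 2
Reactants: 2 2-[3-(benzyloxy)-4-methoxyphenyl]-1,3-dithiane; 3 (5R)-5-(l-menthyloxy)furan-2(5H)-one; 4 4-(benzyloxy)-3-methoxybenzaldehyde
Product: 8 trans-fused 1-aryltetralin menthyloxy lactone (spiro-1,3-dithiane at C4), via lithiodithiane 5 (not isolated), via lithium enolate 6 (not isolated), via aldol adduct 7 (not isolated)
Conditions: n-BuLi, THF, −78 °C; then 3, −78 °C; then 4, −78 °C; then TFA (excess), CH2Cl2, −78 °C → rt (one pot)
Reagents that add atoms: none
Why: n-BuLi deprotonates 2 to the soft dithianyl anion 5, which adds 1,4 to butenolide 3 anti to the menthyloxy group; enolate 6 attacks aldehyde 4 anti to the new dithianyl substituent to give carbinol 7 (both carbinol epimers), and TFA ionises this carbinol to a 4-benzyloxybenzylic (quinone-methide-type) cation at C1 that is captured by the arene carbon para to the C6 benzyloxy group (C8a) with loss of water. The closest known reaction types are the tandem conjugate addition–aldol reaction of lithiated 2-aryl-1,3-dithianes with 5-alkoxybutenolides and the acid-mediated Friedel–Crafts cyclisation of β-benzyl-α-(α-hydroxybenzyl)butyrolactones to 1-aryltetralins. The six-membered ring closes by intramolecular electrophilic aromatic substitution at C1–C8a (cationic closure, exo with respect to the departing C1–O bond), the γ-lactone being already in place as a temporary ring. C3 is controlled by the acetal stereocentre (steric approach control), C2 by C3 (trans trapping of the enolate) and C1 by C2 through a chair-like transition state with the pendant aryl group pseudo-equatorial and trans to the C2 acyl group; both epimers of 7 converge through the common planar cation. The step needs 1,4- over 1,2-addition (secured by the aryl-stabilised soft anion at −78 °C), arylation para and not ortho to the benzyloxy group (the ortho site lies between two substituents) and ring closure faster than loss of the C2 proton (secured by the electron-rich dialkoxyarene placed for six-membered closure).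

Step 3
Reactants: 8 trans-fused 1-aryltetralin menthyloxy lactone (spiro-1,3-dithiane at C4)
Product: 9 (1S,2R,3R)-2,3-bis(hydroxymethyl) dibenzyl ether carrying the spiro-1,3-dithiane at C4
Conditions: LiAlH4, THF, 0 °C → reflux; aq. NaOH work-up
Reagents that add atoms: none
Why: Hydride reduction of the acylal-type lactone should reduce the carbonyl carbon and, after ring opening and loss of menthoxide, the former acetal carbon as well, so that both become CH2OH; the dithiane and benzyl ethers are inert and C1–C3 are untouched.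

Step 4
Reactants: 9 (1S,2R,3R)-2,3-bis(hydroxymethyl) dibenzyl ether carrying the spiro-1,3-dithiane at C4
Product: 10 (1S,2R,3R)-1-(4-hydroxy-3-methoxyphenyl)-2,3-bis(hydroxymethyl)-7-methoxy-1,2,3,4-tetrahydronaphthalen-6-ol
Conditions: Raney Ni (W-2, large excess), H2 (1 atm), EtOH, reflux
Reagents that add atoms: none
Why: Mozingo reductive desulfurisation should turn the benzylic dithioketal into the C4 methylene, and the same nickel/H2 system should hydrogenolyse both aryl benzyl ethers; no C–C or C–O bond at a stereocentre is broken.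

Compound list
1 | 3-(benzyloxy)-4-methoxybenzaldehyde (O-benzylisovanillin) | COc1ccc(C=O)cc1OCc1ccccc1 | starting material
2 | 2-[3-(benzyloxy)-4-methoxyphenyl]-1,3-dithiane | COc1ccc(C2SCCCS2)cc1OCc1ccccc1 | intermediate
3 | (5R)-5-{[(1R,2S,5R)-5-methyl-2-(propan-2-yl)cyclohexyl]oxy}furan-2(5H)-one, (5R)-5-(l-menthyloxy)furanone | O=C1C=C[C@H](O[C@@H]2C[C@H](C)CC[C@H]2C(C)C)O1 | starting material
4 | 4-(benzyloxy)-3-methoxybenzaldehyde (O-benzylvanillin) | COc1cc(C=O)ccc1OCc1ccccc1 | starting material
5 | 2-[3-(benzyloxy)-4-methoxyphenyl]-2-lithio-1,3-dithiane (not isolated) | [Li]C1(c2ccc(OC)c(OCc3ccccc3)c2)SCCCS1 | intermediate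
6 | lithium enolate of (4R,5R)-4-{2-[3-(benzyloxy)-4-methoxyphenyl]-1,3-dithian-2-yl}-5-(l-menthyloxy)dihydrofuran-2(3H)-one, dithianyl group anti to menthyloxy (not isolated) | [Li]OC1=C[C@@H](C2(c3ccc(OC)c(OCc4ccccc4)c3)SCCCS2)[C@H](O[C@@H]2C[C@H](C)CC[C@H]2C(C)C)O1 | intermediate
7 | (3S,4R,5R)-3-{[4-(benzyloxy)-3-methoxyphenyl](hydroxy)methyl}-4-{2-[3-(benzyloxy)-4-methoxyphenyl]-1,3-dithian-2-yl}-5-(l-menthyloxy)dihydrofuran-2(3H)-one, 3,4-trans and 4,5-trans, both carbinol epimers (not isolated) | O=C1O[C@@H](O[C@@H]2C[C@H](C)CC[C@H]2C(C)C)[C@H](C2(c3ccc(OC)c(OCc4ccccc4)c3)SCCCS2)[C@H]1C(O)c1ccc(OCc2ccccc2)c(OC)c1 | intermediate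
8 | (1S,2R,3R)-6-(benzyloxy)-1-[4-(benzyloxy)-3-methoxyphenyl]-7-methoxytetralin with a spiro-1,3-dithiane at C4 and a trans-fused γ-lactone C2–C(=O)–O–CH(O-l-menthyl)–C3 (acetal carbon R); aryl trans to C2 acyl, C2/C3 trans | O=C1O[C@@H](O[C@@H]3C[C@H](C)CC[C@H]3C(C)C)[C@H]2[C@H]1[C@@H](c1ccc(OCc3ccccc3)c(OC)c1)c1cc(OC)c(OCc3ccccc3)cc1C21SCCCS1 | intermediate
9 | (1S,2R,3R)-6-(benzyloxy)-1-[4-(benzyloxy)-3-methoxyphenyl]-2,3-bis(hydroxymethyl)-7-methoxytetralin with a spiro-1,3-dithiane at C4 (all-trans) | COc1cc([C@H]2c3cc(OC)c(OCc4ccccc4)cc3C3(SCCCS3)[C@@H](CO)[C@@H]2CO)ccc1OCc1ccccc1 | intermediate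
10 | (1S,2R,3R)-1-(4-hydroxy-3-methoxyphenyl)-2,3-bis(hydroxymethyl)-7-methoxy-1,2,3,4-tetrahydronaphthalen-6-ol | COc1cc([C@H]2c3cc(OC)c(O)cc3C[C@@H](CO)[C@@H]2CO)ccc1O | target

Total step count: 4
Longest linear sequence: 4 steps (1 → 2 → 8 → 9 → 10)

Steps most likely to fail

1. Step 2. The ring closure may stall in the ether-containing acidic medium. A dithiane sulfur may also intercept the C1 cation (sulfonium formation, sulfur shift), or the cation may lose the C2 proton before the arene attacks. The fallback sets out from compound 7, which is then isolated by stopping the one-pot sequence after the aldol stage with aqueous NH4Cl. Sulfur is removed before ring closure: nickel boride (NiCl2·6H2O, NaBH4, MeOH–THF, 0 °C) should give the sulfur-free β-benzyl-α-(hydroxybenzyl) menthyloxy lactone F1. Classical Friedel–Crafts closure of this carbinol in TFA–CH2Cl2 at 0 °C should give the aryltetralin menthyloxy lactone F2 with a C4 methylene. LiAlH4 in THF should give the dibenzyl ether of the target F3, and hydrogenolysis (H2, Pd/C, EtOAc–MeOH) comes back to the route at compound 10.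

2. Step 4. Sulfur may poison the nickel surface so that cleavage of the aryl benzyl ethers is incomplete, or desulfurisation may run through a C3=C4 alkene whose re-hydrogenation would erode the configuration at C3. The fallback sets out from compound 9 and separates the two tasks without hydrogenation on a sulfided surface. Debenzylation with BCl3 and pentamethylbenzene (CH2Cl2, −78 °C) should give the bis-phenol dithiane diol F4. Low-temperature nickel boride desulfurisation (NiCl2·6H2O, NaBH4, MeOH–THF, 0 °C) then comes back to the route at compound 10.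

3. Step 3. The reduction may stall at the lactol stage, or C3 may epimerise through the α-branched aldehyde that is released when menthoxide leaves. The fallback sets out from compound 8 and removes the auxiliary in a separate, milder operation: KOH and NaBH4 in aqueous EtOH–THF followed by acidification (HCl) should give the simple trans-fused γ-lactone F5 (lactone CH2 on C3). LiAlH4 reduction of this ordinary lactone comes back to the route at compound 9.

Further compounds
F1 | step 2 | (3S,4R,5R)-4-[3-(benzyloxy)-4-methoxybenzyl]-3-{[4-(benzyloxy)-3-methoxyphenyl](hydroxy)methyl}-5-(l-menthyloxy)dihydrofuran-2(3H)-one, both carbinol epimers | O=C1O[C@@H](O[C@@H]2C[C@H](C)CC[C@H]2C(C)C)[C@H](Cc2ccc(OC)c(OCc3ccccc3)c2)[C@H]1C(O)c1ccc(OCc2ccccc2)c(OC)c1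
F2 | step 2 | (1S,2R,3R)-6-(benzyloxy)-1-[4-(benzyloxy)-3-methoxyphenyl]-7-methoxytetralin with trans-fused γ-lactone C2–C(=O)–O–CH(O-l-menthyl)–C3 and C4 methylene | O=C1O[C@@H](O[C@@H]3C[C@H](C)CC[C@H]3C(C)C)[C@H]2[C@H]1[C@@H](c1ccc(OCc3ccccc3)c(OC)c1)c1cc(OC)c(OCc3ccccc3)cc1C2
F3 | step 2 | (1S,2R,3R)-6-(benzyloxy)-1-[4-(benzyloxy)-3-methoxyphenyl]-2,3-bis(hydroxymethyl)-7-methoxy-1,2,3,4-tetrahydronaphthalene | COc1cc([C@H]2c3cc(OC)c(OCc4ccccc4)cc3C[C@@H](CO)[C@@H]2CO)ccc1OCc1ccccc1
F4 | step 4 | (1S,2R,3R)-1-(4-hydroxy-3-methoxyphenyl)-2,3-bis(hydroxymethyl)-7-methoxytetralin-6-ol with a spiro-1,3-dithiane at C4 | COc1cc([C@H]2c3cc(OC)c(O)cc3C3(SCCCS3)[C@@H](CO)[C@@H]2CO)ccc1O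
F5 | step 3 | (1S,2R,3R)-6-(benzyloxy)-1-[4-(benzyloxy)-3-methoxyphenyl]-7-methoxytetralin with a spiro-1,3-dithiane at C4 and trans-fused γ-lactone C2–C(=O)–O–CH2–C3 | O=C1OC[C@H]2[C@H]1[C@@H](c1ccc(OCc3ccccc3)c(OC)c1)c1cc(OC)c(OCc3ccccc3)cc1C21SCCCS1
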